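(Readings and results were generated by integration for substances that don't exist; the scatter is artificial.)

The ring is a passing stock: eta shows it climbing and then falling, so what you collect depends on when you stop.

| flask | substrate | activator | capture agent | temperature | remark | time |
|---|---|---|---|---|---|---|
| eta | 0.70 M | 0.525 M | 0.050 M | −10 °C | run made earlier |  |
| gamma | 1.1 M | 0.525 M | 0.050 M | 12 °C | run made earlier |  |
| elm | 0.50 M | 0.525 M | 0.0500 M |  | at 20 °C until 4.0 min, from then on at −20 °C | 6.0 min |
| oak | 0.50 M | 0.525 M | 0.0500 M | −20 °C |  | 6.0 min |
| maple | 0.50 M | 0.525 M | 0.0500 M | 0 °C |  | 6.0 min |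
| cedar | 0.50 M | 0.525 M | 0.0500 M | 20 °C |  | 6.0 min |

| eta: time / min | eta: ring / % | gamma: time / s | gamma: ring / % |
|---|---|---|---|
| 0.333 | 5.5 | 10.0 | 6.5 |
| 0.667 | 10.6 | 25.0 | 3.0 |
| 1.33 | 14.3 | 40.0 | 3.0 |
| 2.50 | 11.2 | 60.0 | 3.6 |
| 5.00 | 6.9 | 90.0 | 4.6 |

(readings scatter by 1 percentage point)

* which flask leads in amount of ring, in percent of the substrate charged ("all alike" within 1.5 percentage points) (elm / oak / maple / cedar / all alike)
* how much ring is there at the end, in percent of the substrate charged: elm
* how much ring is there at the end, in percent of the substrate charged: oak
* how much ring is there at the end, in percent of the substrate charged: maple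
* how much ring is there at the end, in percent of the substrate charged: cedar

- percentages count the substrate that a species holds: one open dimer counts as two
- ring is meant together with its crystals
- solid, in amounts per volume of the solution: crystals
- steps thought possible: substrate + activator -> activated form; crystals <-> ring; ring <-> isomer of the product; capture agent + activated form -> trapped intermediate; substrate + activated form -> open dimer; activated form -> ring

**Smaller charge.** In the four flasks substrate is the limiting reagent, 0.50 M against 0.525 M of activator. Its balance loses substrate to activator and to activated form, and per unit of substrate the first loss follows the activator, charged at 0.525 M in eta and gamma too. So I let temperature set the clock, though eta and gamma differ in substrate too, 0.70 M against 1.1 M, and my ratio below cannot part the two changes.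

**Peak time.** Eta's highest reading is 14.3% at 1.33 min, at −10 °C. Its fall to 6.9% gives about 0.199 min⁻¹, and gamma's first fall gives 3.09 min⁻¹ at 12 °C. Ring still being made may sit in both, so I trust just their ratio, 15.5. Stretching the time of eta's highest reading by that ratio, geometrically in temperature, gives 4.63 min at −20 °C. That makes 1.30 for oak: the age number, run time over peak time at the flask's temperature.

**Reading it.** With the charges of activator and capture agent held and the substrate charge set aside, I read an age near one as stopping near the maximum, and an age far above one as long past it. Oak stops just past, so I expect about eta's highest reading, though that came from 0.70 M of substrate and oak holds 0.50 M. Maple reaches 15.7 and cedar, extrapolated, 191, so I put both between gamma's low of 3.0% and eta's last 6.9%. Oak should lead.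

**One number?** Not quite. Elm spends 4.0 min at cedar's temperature, then a cold tail of age 0.432. That age speaks of how far elm's ring moves after cooling, not towards what level, so I leave elm in that same band, with less trust.

**The outcome.** The forecast also chose oak, at 18% against 7% for elm, 8% for maple and 6.5% for cedar, reasoning that “oak keeps most of its ring”. The flasks give 16.1% in oak, 8.61% in elm, 6.79% in maple and 4.90% in cedar, so oak leads, and elm stands above my band.

    substrate + activator → activated form (k = 0.00820 L mol⁻¹ s⁻¹, Ea = 45.0 kJ mol⁻¹)
    crystals ⇌ ring, rate k2*(cs2 - [ring]) while solid is left; crystals form when [ring] > cs2 (solubility = 0.210 M, k = 0.110 s⁻¹)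
    ring ⇌ isomer of the product (K = 5.20, k = 0.00420 s⁻¹, Ea = 69.0 kJ mol⁻¹, ΔH = 17.0 kJ mol⁻¹)
    capture agent + activated form → trapped intermediate (k = 0.0700 L mol⁻¹ s⁻¹, Ea = 45.0 kJ mol⁻¹)
    substrate + activated form → open dimer (k = 0.0830 L mol⁻¹ s⁻¹, Ea = 37.0 kJ mol⁻¹)
    activated form → ring (k = 0.0440 s⁻¹, Ea = 60.0 kJ mol⁻¹)
    (constants at −20 °C)

**Past the peak.** In oak at 1.56 min dissolved ring is made 2.82 times as fast as it is used, each step taken net, and at 6.00 min that ratio is 0.824, so oak, at age 1.30, ends past its maximum. Cedar, at age 191, is long past it, and its ring reads 4.90% at the end and 4.91% at 60.0 min.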